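The route rests on cutting the 5,5-dimethyl-2(5H)-furanylidene ring at O1–C5 and C2–C3. Its C3H=C4H–C5Me2 segment is 3,3-dimethylcyclopropene with one ring σ bond opened. O1–C2 together with the exocyclic C(CHO) is a formylketene, carried as a methyl (E)-β-methoxyacrylate. In the key step cationic gold releases the cyclopropene strain as a gold allyl cation that adds across the ester C=O (formal [3+2]). Loss of two methanols then unveils the ring, the push–pull alkene and the formyl group in one operation. The precursor is an acyclic β-methoxyacrylate whose two stereocentres come from an Ireland–Claisen rearrangement with chirality transfer from (S)-but-3-yn-2-ol.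

Key step: step 10

Assumption: 3,3-dimethylcyclopropene is treated as not commercially available and is made in steps 8 and 9. Locants C1–C5 in the Why lines are those of the pentanoic acid chain of the target (C2 and C3 are the stereocentres); primed locants are those of the furan ring.

Step 1
Reactants: 1 2-(3-chloropropyl)-2-methyl-1,3-dioxolane; 2 diketene (4-methylideneoxetan-2-one)
Product: 4 3-methylidene-6-(2-methyl-1,3-dioxolan-2-yl)hexanoic acid, via Grignard reagent 3 (not isolated)
Conditions: Mg, THF, reflux; then 2, CoI2 (5 mol %), THF, −30 to 0 °C; cold aq. citric acid to pH 4–5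
Reagents that add atoms: none
Why: The cobalt-catalysed ring-opening cross-coupling of an alkyl Grignard reagent at the vinylic C–O bond of diketene is a known route to 3-methylidene alkanoic acids, places the 1,1-disubstituted alkene β,γ to the acid without an olefination, and spares the ketal because the work-up stays weakly acidic.

Step 2
Reactants: 5 methyl (E)-3-methoxyprop-2-enoate
Product: 7 methyl (Z)-2-iodo-3-methoxyprop-2-enoate, via iodoacetate adduct 6 (not isolated)
Conditions: NIS, AcOH, CH2Cl2, rt; then Et3N, rt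
Reagents that add atoms: N-iodosuccinimide, O=C1CCC(=O)N1I
Why: Iodoacetoxylation of the enol ether followed by base-induced loss of acetic acid (addition–elimination α-iodination) is the standard access to this iodide, with iodine ending cis to the methoxy group.

Step 3
Reactants: 7 methyl (Z)-2-iodo-3-methoxyprop-2-enoate; 8 (S)-but-3-yn-2-ol
Product: 9 methyl (2E,5S)-5-hydroxy-2-(methoxymethylidene)hex-3-ynoate
Conditions: PdCl2(PPh3)2 (3 mol %), CuI (6 mol %), Et3N, THF, rt
Reagents that add atoms: none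
Why: Sonogashira coupling of an electron-poor alkenyl iodide runs at room temperature with retention of the alkene geometry (the descriptor changes only by priority) and does not touch the carbinol stereocentre.

Step 4
Reactants: 9 methyl (2E,5S)-5-hydroxy-2-(methoxymethylidene)hex-3-ynoate; 4 3-methylidene-6-(2-methyl-1,3-dioxolan-2-yl)hexanoic acid
Product: 10 (2S,5E)-6-methoxy-5-(methoxycarbonyl)hex-5-en-3-yn-2-yl 3-methylidene-6-(2-methyl-1,3-dioxolan-2-yl)hexanoate
Conditions: N,N'-diisopropylcarbodiimide, DMAP (5 mol %), CH2Cl2, 0 °C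
Reagents that add atoms: none
Why: Steglich-type carbodiimide esterification acylates the secondary propargylic alcohol with retention at the carbinol carbon, and low temperature with little DMAP keeps the β,γ-alkene of the acid out of conjugation.

Step 5
Reactants: 10 (2S,5E)-6-methoxy-5-(methoxycarbonyl)hex-5-en-3-yn-2-yl 3-methylidene-6-(2-methyl-1,3-dioxolan-2-yl)hexanoate
Product: 11 (2S,3Z,5E)-6-methoxy-5-(methoxycarbonyl)hexa-3,5-dien-2-yl 3-methylidene-6-(2-methyl-1,3-dioxolan-2-yl)hexanoate
Conditions: H2 (1 atm), Pd/CaCO3 poisoned with Pb(OAc)2 (Lindlar catalyst), quinoline, EtOAc, rt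
Reagents that add atoms: none
Why: Lindlar semihydrogenation gives the Z-alkene by syn addition of hydrogen, is run on the ester so that no free Z-hydroxy ester can lactonise, and leaves the hindered 1,1-disubstituted and trisubstituted alkenes alone.

Step 6
Reactants: 11 (2S,3Z,5E)-6-methoxy-5-(methoxycarbonyl)hexa-3,5-dien-2-yl 3-methylidene-6-(2-methyl-1,3-dioxolan-2-yl)hexanoate
Product: 14 triisopropylsilyl (2R,3S,4E)-3-[(1E)-1,3-dimethoxy-3-oxoprop-1-en-2-yl]-2-[5-(2-methyl-1,3-dioxolan-2-yl)pent-1-en-2-yl]hex-4-enoate, via lithium enolate 12 (not isolated), via silyl ketene acetal 13 (not isolated)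
Conditions: LiN(i-Pr)2 (LDA), THF–DMPU (4:1), −78 °C; TIPSOTf, −78 to 40 °C; pH 7 buffer
Reagents that add atoms: triisopropylsilyl trifluoromethanesulfonate, CC(C)[Si](C(C)C)(C(C)C)OS(=O)(=O)C(F)(F)F
Why: In this Ireland–Claisen rearrangement the DMPU medium and the conjugating alkenyl group favour the Z(O)-enolate, and its Z-ketene acetal reacts through the chair with the carbinol methyl group equatorial (the other chair has a 1,3-diaxial clash with the Z-substituent), so the S carbinol centre is relayed to 3S, the Z/Z pairing gives the anti 2R,3S relation, and the new alkene is E.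

Step 7
Reactants: 14 triisopropylsilyl (2R,3S,4E)-3-[(1E)-1,3-dimethoxy-3-oxoprop-1-en-2-yl]-2-[5-(2-methyl-1,3-dioxolan-2-yl)pent-1-en-2-yl]hex-4-enoate
Product: 15 triisopropylsilyl (2R,3S,4E)-3-[(1E)-1,3-dimethoxy-3-oxoprop-1-en-2-yl]-2-[5-(2-methyl-1,3-dioxolan-2-yl)pent-1-en-2-yl]-5-(4,4,5,5-tetramethyl-1,3,2-dioxaborolan-2-yl)pent-4-enoate
Conditions: vinylboronic acid pinacol ester (3 equiv), second-generation Hoveyda–Grubbs catalyst (5 mol %), CH2Cl2, 40 °C
Reagents that add atoms: vinylboronic acid pinacol ester, C=CB1OC(C)(C)C(C)(C)O1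
Why: In this olefin cross-metathesis the E-propenyl group exchanges its ethylidene end for the borylmethylidene unit with loss of volatile propene, the E-alkenylboronate is the thermodynamic product, and the 1,1-disubstituted alkene next to branched C2 and the trisubstituted push–pull alkene belong to the least reactive olefin classes.

Step 8
Reactants: 16 3-methylbut-2-enal
Product: 17 N'-[(1E)-3-methylbut-2-en-1-ylidene]-4-methylbenzenesulfonohydrazide
Conditions: TsNHNH2, MeOH, rt
Reagents that add atoms: 4-methylbenzenesulfonohydrazide, Cc1ccc(cc1)S(=O)(=O)NN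
Why: Condensation of the enal with tosylhydrazide (hydrazone formation) takes place at the carbonyl group only and gives the crystalline E-hydrazone.

Step 9
Reactants: 17 N'-[(1E)-3-methylbut-2-en-1-ylidene]-4-methylbenzenesulfonohydrazide
Product: 20 3,3-dimethylcyclopropene, via sodium salt 18 (not isolated), via diazoalkene 19 (not isolated)
Conditions: NaOMe, MeOH, then evaporation to dryness; dry salt, 140–160 °C, reduced pressure, trap at −78 °C
Reagents that add atoms: none
Why: In this aprotic Bamford–Stevens reaction the dry salt loses sulfinate to the vinyl diazoalkane, loss of N2 closes the three-membered ring (a known entry to alkylcyclopropenes), and the volatile product leaves the hot zone as it forms.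

Step 10
Reactants: 15 triisopropylsilyl (2R,3S,4E)-3-[(1E)-1,3-dimethoxy-3-oxoprop-1-en-2-yl]-2-[5-(2-methyl-1,3-dioxolan-2-yl)pent-1-en-2-yl]-5-(4,4,5,5-tetramethyl-1,3,2-dioxaborolan-2-yl)pent-4-enoate; 20 3,3-dimethylcyclopropene
Product: 22 triisopropylsilyl (2R,3S,4E)-3-[(1E)-1-(5,5-dimethylfuran-2(5H)-ylidene)-2-oxoethyl]-2-[5-(2-methyl-1,3-dioxolan-2-yl)pent-1-en-2-yl]-5-(4,4,5,5-tetramethyl-1,3,2-dioxaborolan-2-yl)pent-4-enoate, via cyclic ketal 21 (not isolated)
Conditions: 20 (5 equiv, slow addition as a cold CH2Cl2 solution), Ph3PAuNTf2 (5 mol %), 4 Å MS, CH2Cl2, −20 °C to rt; then wet silica gel, rt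
Reagents that add atoms: water, O
Why: Proposed new method: Ph3PAu+ opens the strained alkene of 20 to the gold-stabilised 1,1-dimethylallyl cation (Au–CH=CH–CMe2+), the ester carbonyl oxygen of 15 adds to its tertiary end (O1'–C5' bond), and, as the medium holds no proton source, the vinyl–gold carbon can only be discharged on the trialkoxyallyl cation just formed, at the former ester carbon (C2'–C3' bond), to give ketal 21 and free gold; 21 ionises with loss of methanol and wet silica hydrolyses the methyl oxocarbenium end to the formyl group. The closest known reaction types are the gold-catalysed, C3-selective addition of oxygen nucleophiles to 3,3-disubstituted cyclopropenes and the [3+2] cycloaddition of gold-containing all-carbon 1,3-dipoles with aldehydes to 2,5-dihydrofurans; new is a carboxyl-level C=O as the two-atom partner, which turns the adduct into an alkylidene ring by loss of its alkoxy group. The one ring is closed as a formal [3+2] annulation (opened cyclopropene σ bond across C=O) whose second bond forms by 5-endo-trig attack of the Z-vinylgold on the carboxonium carbon; E and Z gold allyl cations interconvert through the carbene form and O-capture is reversible, so only the Z form is drained. No lasting stereocentre is made (the ketal carbon of 21 is planarised again), C2 and C3 are safe in the aprotic, base-free medium, and the E geometry of the push–pull alkene is set thermodynamically through its low rotation barrier, the branched C3 lying next to O1' and not next to C3'–H. The step needs one oxygen out of nine and O- over alkene attack: the β-methoxy group makes this carbonyl a vinylogous carbonate and the most Lewis-basic site, the silyl ester is shielded, ketal and boronate oxygens are weak or hindered donors that can only add reversibly, the alkenylboronate is electron-poor, and slow addition of excess 20 holds down its oligomerisation and cyclopropanation of the 1,1-disubstituted alkene.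

Step 11
Reactants: 22 triisopropylsilyl (2R,3S,4E)-3-[(1E)-1-(5,5-dimethylfuran-2(5H)-ylidene)-2-oxoethyl]-2-[5-(2-methyl-1,3-dioxolan-2-yl)pent-1-en-2-yl]-5-(4,4,5,5-tetramethyl-1,3,2-dioxaborolan-2-yl)pent-4-enoate
Product: 23 triisopropylsilyl (2R,3S)-3-[(1E)-1-(5,5-dimethylfuran-2(5H)-ylidene)-2-oxoethyl]-2-[5-(2-methyl-1,3-dioxolan-2-yl)pent-1-en-2-yl]-5-oxopentanoate
Conditions: NaBO3·4H2O, THF–pH 7 phosphate buffer, 0 °C to rt
Reagents that add atoms: sodium perborate, [Na+].[Na+].O[B-]1(O)OO[B-](O)(O)OO1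
Why: Oxidation of the alkenylboronate (1,2-shift of carbon from boron to oxygen) gives the enol borate and, on hydrolysis, the CH2CHO arm directly, while the buffered reagent is too mild to attack the deactivated push–pull enal or to epimerise C2.

Step 12
Reactants: 23 triisopropylsilyl (2R,3S)-3-[(1E)-1-(5,5-dimethylfuran-2(5H)-ylidene)-2-oxoethyl]-2-[5-(2-methyl-1,3-dioxolan-2-yl)pent-1-en-2-yl]-5-oxopentanoate
Product: 24 (2R,3S)-3-[(1E)-1-(5,5-dimethylfuran-2(5H)-ylidene)-2-oxoethyl]-5-oxo-2-(6-oxohept-1-en-2-yl)pentanoic acid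
Conditions: aq. HF, MeCN, 0 °C to rt
Reagents that add atoms: water, O
Why: In this combined desilylation and acetal hydrolysis, fluoride cleaves the silyl ester and the mildly acidic water opens the dioxolane, while the vinylogous-ester character of the furanylidene enal protects its enol ether and an acidic medium cannot epimerise C2 through an enolate.

Compound list
1 | 2-(3-chloropropyl)-2-methyl-1,3-dioxolane | CC1(CCCCl)OCCO1 | starting material
2 | diketene (4-methylideneoxetan-2-one) | C=C1CC(=O)O1 | starting material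
3 | [3-(2-methyl-1,3-dioxolan-2-yl)propyl]magnesium chloride | CC1(CCC[Mg]Cl)OCCO1 | intermediate
4 | 3-methylidene-6-(2-methyl-1,3-dioxolan-2-yl)hexanoic acid | C=C(CC(=O)O)CCCC1(C)OCCO1 | intermediate
5 | methyl (E)-3-methoxyprop-2-enoate | CO/C=C/C(=O)OC | starting material
6 | methyl 3-acetoxy-2-iodo-3-methoxypropanoate (racemic, diastereomer mixture) | COC(OC(C)=O)C(I)C(=O)OC | intermediate
7 | methyl (Z)-2-iodo-3-methoxyprop-2-enoate | CO/C=C(I)/C(=O)OC | intermediate
8 | (S)-but-3-yn-2-ol | C[C@H](O)C#C | starting material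
9 | methyl (2E,5S)-5-hydroxy-2-(methoxymethylidene)hex-3-ynoate | CO/C=C(\C#C[C@H](C)O)C(=O)OC | intermediate
10 | (2S,5E)-6-methoxy-5-(methoxycarbonyl)hex-5-en-3-yn-2-yl 3-methylidene-6-(2-methyl-1,3-dioxolan-2-yl)hexanoate | C=C(CCCC1(C)OCCO1)CC(=O)O[C@@H](C)C#C/C(=C\OC)C(=O)OC | intermediate
11 | (2S,3Z,5E)-6-methoxy-5-(methoxycarbonyl)hexa-3,5-dien-2-yl 3-methylidene-6-(2-methyl-1,3-dioxolan-2-yl)hexanoate | C=C(CCCC1(C)OCCO1)CC(=O)O[C@@H](C)/C=C\C(=C/OC)C(=O)OC | intermediate
12 | lithium Z(O)-enolate of 11 (alkenyl group cis to OLi) | C=C(CCCC1(C)OCCO1)/C=C(\[O-])O[C@@H](C)/C=C\C(=C/OC)C(=O)OC.[Li+] | intermediate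
13 | (Z)-O-triisopropylsilyl ketene acetal of 11 (alkenyl group cis to OSi) | C=C(CCCC1(C)OCCO1)/C=C(\O[Si](C(C)C)(C(C)C)C(C)C)O[C@@H](C)/C=C\C(=C/OC)C(=O)OC | intermediate
14 | triisopropylsilyl (2R,3S,4E)-3-[(1E)-1,3-dimethoxy-3-oxoprop-1-en-2-yl]-2-[5-(2-methyl-1,3-dioxolan-2-yl)pent-1-en-2-yl]hex-4-enoate | C=C(CCCC1(C)OCCO1)[C@H](C(=O)O[Si](C(C)C)(C(C)C)C(C)C)[C@H](/C=C/C)/C(=C\OC)C(=O)OC | intermediate
15 | triisopropylsilyl (2R,3S,4E)-3-[(1E)-1,3-dimethoxy-3-oxoprop-1-en-2-yl]-2-[5-(2-methyl-1,3-dioxolan-2-yl)pent-1-en-2-yl]-5-(4,4,5,5-tetramethyl-1,3,2-dioxaborolan-2-yl)pent-4-enoate | C=C(CCCC1(C)OCCO1)[C@H](C(=O)O[Si](C(C)C)(C(C)C)C(C)C)[C@H](/C=C/B1OC(C)(C)C(C)(C)O1)/C(=C\OC)C(=O)OC | intermediate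
16 | 3-methylbut-2-enal | CC(C)=CC=O | starting material
17 | N'-[(1E)-3-methylbut-2-en-1-ylidene]-4-methylbenzenesulfonohydrazide | CC(C)=C/C=N/NS(=O)(=O)c1ccc(C)cc1 | intermediate
18 | sodium salt of 17 | CC(C)=C/C=N/[N-]S(=O)(=O)c1ccc(C)cc1.[Na+] | intermediate
19 | 1-diazo-3-methylbut-2-ene | CC(C)=CC=[N+]=[N-] | intermediate
20 | 3,3-dimethylcyclopropene | CC1(C)C=C1 | intermediate
21 | triisopropylsilyl (2R,3S,4E)-3-[(1E)-2-methoxy-1-(2-methoxy-5,5-dimethyl-2,5-dihydrofuran-2-yl)ethenyl]-2-[5-(2-methyl-1,3-dioxolan-2-yl)pent-1-en-2-yl]-5-(4,4,5,5-tetramethyl-1,3,2-dioxaborolan-2-yl)pent-4-enoate (both epimers at the ketal carbon) | C=C(CCCC1(C)OCCO1)[C@H](C(=O)O[Si](C(C)C)(C(C)C)C(C)C)[C@H](/C=C/B1OC(C)(C)C(C)(C)O1)/C(=C\OC)C1(OC)C=CC(C)(C)O1 | intermediate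
22 | triisopropylsilyl (2R,3S,4E)-3-[(1E)-1-(5,5-dimethylfuran-2(5H)-ylidene)-2-oxoethyl]-2-[5-(2-methyl-1,3-dioxolan-2-yl)pent-1-en-2-yl]-5-(4,4,5,5-tetramethyl-1,3,2-dioxaborolan-2-yl)pent-4-enoate | C=C(CCCC1(C)OCCO1)[C@H](C(=O)O[Si](C(C)C)(C(C)C)C(C)C)[C@H](/C=C/B1OC(C)(C)C(C)(C)O1)/C(C=O)=C1/C=CC(C)(C)O1 | intermediate
23 | triisopropylsilyl (2R,3S)-3-[(1E)-1-(5,5-dimethylfuran-2(5H)-ylidene)-2-oxoethyl]-2-[5-(2-methyl-1,3-dioxolan-2-yl)pent-1-en-2-yl]-5-oxopentanoate | C=C(CCCC1(C)OCCO1)[C@H](C(=O)O[Si](C(C)C)(C(C)C)C(C)C)[C@H](CC=O)/C(C=O)=C1/C=CC(C)(C)O1 | intermediate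
24 | (2R,3S)-3-[(1E)-1-(5,5-dimethylfuran-2(5H)-ylidene)-2-oxoethyl]-5-oxo-2-(6-oxohept-1-en-2-yl)pentanoic acid | C=C(CCCC(C)=O)[C@H](C(=O)O)[C@H](CC=O)/C(C=O)=C1/C=CC(C)(C)O1 | target

Total step count: 12. Longest linear sequence: 9 (steps 2, 3, 4, 5, 6, 7, 10, 11, 12).

Steps most likely to fail

1. Step 10 (bears the label "Proposed new method:").
   - What may go wrong: gold-induced oligomerisation of the cyclopropene may outrun capture by the ester oxygen. The carbene-like form may cyclopropanate the 1,1-disubstituted alkene. O-capture may simply revert because the vinylgold closes too slowly on the strongly stabilised cation.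
   - Fallback (known chemistry): the ring bonds are made one after the other and the ring oxygen comes from a tertiary alcohol. It sets out from 14 and comes back at 22.
   - HF·pyridine in THF frees the carboxylic acid F1.
   - The lithium salt of F1 is acylated at the methyl ester by (Z)-3-methyl-3-(triethylsilyloxy)but-1-enyllithium (from the Z-iodide and t-BuLi, −78 °C) to give the Z-γ-silyloxy dienone F2.
   - PPTS in moist CH2Cl2–MeOH removes the silyl group. The Z-γ-hydroxy enone then closes to its hemiketal and loses methanol by vinylogous elimination to give the furanylidene enal acid F3.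
   - TIPSCl and imidazole give the silyl ester F4, and cross-metathesis with vinylboronic acid pinacol ester as in step 7 returns to 22.

2. Step 6.
   - What may go wrong: incomplete control of the enolate geometry or leakage through a boat transition state would erode the selectivity at C2. Slow rearrangement of the hindered Z-allyl system would leave time for silyl transfer or ketal attack by the triflate.
   - Fallback: reagent control on an achiral ester replaces chirality transfer. It sets out from 7 and 4 and comes back at 15.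
   - Stille coupling of 7 with (E)-3-(tributylstannyl)prop-2-en-1-ol (Pd(PPh3)4, CuI, DMF) gives the E,E-dienol F5.
   - Carbodiimide esterification with 4 gives the primary allylic ester F6.
   - The bromoborane made from BBr3 and an enantiopure 1,2-diphenylethane-1,2-diamine bis(arylsulfonamide), with a tertiary amine at −78 °C, forms a chiral boron ketene acetal that rearranges at −20 °C to the vinyl acid F7. The amine–solvent pair is chosen for the E(O) geometry that matches the E alkene, and the antipode of the controller is chosen for 2R,3S.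
   - Cross-metathesis with vinylboronic acid pinacol ester gives the boronate acid F8, and TIPSCl with imidazole returns to 15.

3. Step 7.
   - What may go wrong: metathesis may be sluggish at the propenyl group next to the branched C3. Methylidene exchange or borylation may compete at the 1,1-disubstituted alkene. Ruthenium hydrides may cause alkene migration.
   - Fallback: hydroboration replaces the metathetic borylation. It sets out from 14 and comes back at 23.
   - Ethenolysis (ethylene, second-generation Hoveyda–Grubbs catalyst, degenerate at the 1,1-disubstituted alkene) gives the vinyl compound F9.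
   - [Ir(cod)Cl]2/dppe-catalysed hydroboration with pinacolborane, selective for the monosubstituted alkene, gives the primary alkylboronate F10.
   - The gold annulation of step 10 gives the furanylidene enal F11, and NaBO3·4H2O gives the primary alcohol F12.
   - Dess–Martin periodinane (NaHCO3, CH2Cl2) returns to 23.

Further compounds
F1 | step 10 | (2R,3S,4E)-3-[(1E)-1,3-dimethoxy-3-oxoprop-1-en-2-yl]-2-[5-(2-methyl-1,3-dioxolan-2-yl)pent-1-en-2-yl]hex-4-enoic acid | C=C(CCCC1(C)OCCO1)[C@H](C(=O)O)[C@H](/C=C/C)/C(=C\OC)C(=O)OC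
F2 | step 10 | (2R,3S,4E)-3-[(1E,4Z)-1-methoxy-6-methyl-3-oxo-6-(triethylsilyloxy)hepta-1,4-dien-2-yl]-2-[5-(2-methyl-1,3-dioxolan-2-yl)pent-1-en-2-yl]hex-4-enoic acid | C=C(CCCC1(C)OCCO1)[C@H](C(=O)O)[C@H](/C=C/C)/C(=C\OC)C(=O)/C=C\C(C)(C)O[Si](CC)(CC)CC
F3 | step 10 | (2R,3S,4E)-3-[(1E)-1-(5,5-dimethylfuran-2(5H)-ylidene)-2-oxoethyl]-2-[5-(2-methyl-1,3-dioxolan-2-yl)pent-1-en-2-yl]hex-4-enoic acid | C=C(CCCC1(C)OCCO1)[C@H](C(=O)O)[C@H](/C=C/C)/C(C=O)=C1/C=CC(C)(C)O1
F4 | step 10 | triisopropylsilyl (2R,3S,4E)-3-[(1E)-1-(5,5-dimethylfuran-2(5H)-ylidene)-2-oxoethyl]-2-[5-(2-methyl-1,3-dioxolan-2-yl)pent-1-en-2-yl]hex-4-enoate | C=C(CCCC1(C)OCCO1)[C@H](C(=O)O[Si](C(C)C)(C(C)C)C(C)C)[C@H](/C=C/C)/C(C=O)=C1/C=CC(C)(C)O1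
F5 | step 6 | methyl (2E,3E)-5-hydroxy-2-(methoxymethylidene)pent-3-enoate | CO/C=C(\C=C\CO)C(=O)OC
F6 | step 6 | (2E,4E)-5-methoxy-4-(methoxycarbonyl)penta-2,4-dien-1-yl 3-methylidene-6-(2-methyl-1,3-dioxolan-2-yl)hexanoate | C=C(CCCC1(C)OCCO1)CC(=O)OC/C=C/C(=C\OC)C(=O)OC
F7 | step 6 | (2R,3S)-3-[(1E)-1,3-dimethoxy-3-oxoprop-1-en-2-yl]-2-[5-(2-methyl-1,3-dioxolan-2-yl)pent-1-en-2-yl]pent-4-enoic acid | C=C(CCCC1(C)OCCO1)[C@H](C(=O)O)[C@H](C=C)/C(=C\OC)C(=O)OC
F8 | step 6 | (2R,3S,4E)-3-[(1E)-1,3-dimethoxy-3-oxoprop-1-en-2-yl]-2-[5-(2-methyl-1,3-dioxolan-2-yl)pent-1-en-2-yl]-5-(4,4,5,5-tetramethyl-1,3,2-dioxaborolan-2-yl)pent-4-enoic acid | C=C(CCCC1(C)OCCO1)[C@H](C(=O)O)[C@H](/C=C/B1OC(C)(C)C(C)(C)O1)/C(=C\OC)C(=O)OC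
F9 | step 7 | triisopropylsilyl (2R,3S)-3-[(1E)-1,3-dimethoxy-3-oxoprop-1-en-2-yl]-2-[5-(2-methyl-1,3-dioxolan-2-yl)pent-1-en-2-yl]pent-4-enoate | C=C(CCCC1(C)OCCO1)[C@H](C(=O)O[Si](C(C)C)(C(C)C)C(C)C)[C@H](C=C)/C(=C\OC)C(=O)OC
F10 | step 7 | triisopropylsilyl (2R,3S)-3-[(1E)-1,3-dimethoxy-3-oxoprop-1-en-2-yl]-2-[5-(2-methyl-1,3-dioxolan-2-yl)pent-1-en-2-yl]-5-(4,4,5,5-tetramethyl-1,3,2-dioxaborolan-2-yl)pentanoate | C=C(CCCC1(C)OCCO1)[C@H](C(=O)O[Si](C(C)C)(C(C)C)C(C)C)[C@H](CCB1OC(C)(C)C(C)(C)O1)/C(=C\OC)C(=O)OC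
F11 | step 7 | triisopropylsilyl (2R,3S)-3-[(1E)-1-(5,5-dimethylfuran-2(5H)-ylidene)-2-oxoethyl]-2-[5-(2-methyl-1,3-dioxolan-2-yl)pent-1-en-2-yl]-5-(4,4,5,5-tetramethyl-1,3,2-dioxaborolan-2-yl)pentanoate | C=C(CCCC1(C)OCCO1)[C@H](C(=O)O[Si](C(C)C)(C(C)C)C(C)C)[C@H](CCB1OC(C)(C)C(C)(C)O1)/C(C=O)=C1/C=CC(C)(C)O1
F12 | step 7 | triisopropylsilyl (2R,3S)-3-[(1E)-1-(5,5-dimethylfuran-2(5H)-ylidene)-2-oxoethyl]-5-hydroxy-2-[5-(2-methyl-1,3-dioxolan-2-yl)pent-1-en-2-yl]pentanoate | C=C(CCCC1(C)OCCO1)[C@H](C(=O)O[Si](C(C)C)(C(C)C)C(C)C)[C@H](CCO)/C(C=O)=C1/C=CC(C)(C)O1
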